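**Retrosynthetic overview**
1. Target 8 ⇒ acyclic (2S,3S)-chlorodiol triene 6 by a double 6-endo bromonium cyclization in the last step: C3–OH closes onto C6=C7 (oxane, ring B), and C10=C11 closes onto the C14=C15 bromonium with water capture at C11 (ring A).
2. 6 ⇒ triol 4 (primary OH → Cl) ⇒ (2S,3S)-2,3-epoxygeranylgeraniol 2 by Payne rearrangement–hydrolysis (C3–O kept, C2 inverted).
3. 2 ⇒ all-trans-geranylgeraniol 1 by Sharpless asymmetric epoxidation (sets C2 and C3).
4. Ring order: no ring exists until the last step; ring B and ring A then form in the same flask.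

Assumption: all-trans-geranylgeraniol (bulk, annatto-derived) is taken as the commercial starting material.
Assumption: the cinchona catalyst is used as the pseudo-enantiomer that presents to Br+ the olefin face giving 6R and 14R.
Convention: locants C1–C20 follow the geranylgeraniol chain (C1 = CH2Cl carbon of the target, C15 = gem-dimethyl carbon); ring A = bromocyclohexanol, ring B = bromo-oxane.

**Step 1**
Reactants: 1 (2E,6E,10E)-3,7,11,15-tetramethylhexadeca-2,6,10,14-tetraen-1-ol (all-trans-geranylgeraniol)
Product: 2 [(2S,3S)-3-methyl-3-[(3E,7E)-4,8,12-trimethyltrideca-3,7,11-trien-1-yl]oxiran-2-yl]methanol ((2S,3S)-2,3-epoxygeranylgeraniol)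
Conditions: Ti(OiPr)4 (5 mol%), L-(+)-diethyl tartrate (7.5 mol%), t-BuOOH (2 equiv), 4 Å MS, CH2Cl2, −20 °C
Reagents that add atoms: tert-butyl hydroperoxide, CC(C)(C)OO
Why: Sharpless asymmetric epoxidation is directed by the allylic OH, so only the C2=C3 olefin reacts, and the L-(+)-tartrate ligand delivers oxygen to the face of the E-allylic alcohol that gives the (2S,3S)-epoxide in high ee.

**Step 2**
Reactants: 2 (2S,3S)-2,3-epoxygeranylgeraniol
Product: 4 (2R,3S,6E,10E)-3,7,11,15-tetramethylhexadeca-6,10,14-triene-1,2,3-triol, via Payne epoxide 3 (not isolated)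
Conditions: NaOH (0.5 M), t-BuOH/H2O 1:1, 75 °C
Reagents that add atoms: water, O
Why: In this Payne rearrangement–opening the C1 alkoxide opens the epoxide at C2 by intramolecular SN2 (inversion at C2, C3–O bond untouched) to give terminal epoxide 3, which hydroxide opens irreversibly at the unhindered C1, so C3 stays S and C2 ends with the arrangement the target needs.

**Step 3**
Reactants: 4 (2R,3S)-triol
Product: 6 (2S,3S,6E,10E)-1-chloro-3,7,11,15-tetramethylhexadeca-6,10,14-triene-2,3-diol, via primary mesylate 5 (not isolated)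
Conditions: MsCl (1.05 equiv), 2,4,6-collidine, CH2Cl2, −10 °C; then LiCl (5 equiv), DMF, 50 °C
Reagents that add atoms: lithium chloride, [Li+].[Cl-] (methanesulfonyl chloride, CS(=O)(=O)Cl, ends only in intermediate 5)
Why: Collidine-mediated sulfonylation takes the primary OH over the hindered secondary and tertiary ones, and chloride displaces the primary mesylate by SN2 without touching a stereocentre (any terminal epoxide formed by O2 participation is reopened by chloride at C1 to the same product).

**Step 4**
Reactants: 6 (2S,3S)-chlorodiol triene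
Product: 8 (1S)-1-[(2S,5R,6S)-5-bromo-6-{2-[(1R,2R,5R)-5-bromo-2-hydroxy-2,6,6-trimethylcyclohexyl]ethyl}-2,6-dimethyloxan-2-yl]-2-chloroethan-1-ol, via bromooxane diene 7 (not isolated)
Conditions: 1,3-dibromo-5,5-dimethylhydantoin (1.1 equiv), (DHQ)2PHAL or (DHQD)2PHAL (10 mol%, whichever leads to the 6R,14R series), H2O (5 equiv), CH2Cl2/(CF3)2CHOH 4:1, −40 °C; aq Na2S2O3
Reagents that add atoms: 1,3-dibromo-5,5-dimethylhydantoin, CC1(C)N(Br)C(=O)N(Br)C1=O; water, O
Why: Proposed new method: the two olefins that must react (C6=C7 and C14=C15) are the same local type (CH2–CH=C(CH3)–), both close 6-endo at the tertiary carbon and both need Br on the same enantioface (6R, 14R), so one chiral Br+ carrier can serve both; at C6=C7 the C3–OH opens the bromonium anti at C7 through the chair with Br, the C8 chain and the chlorohydrin arm equatorial (the substrate's own preference, so matched), giving 6R,7S; at C14=C15 the C10=C11 π bond attacks C15 anti through a chair with Br and the C9 chain equatorial, and water quenches the C11 cation from the equatorial side because the axial side is blocked by the syn-axial C15 methyl, giving 10R,11R,14R; the fluorinated alcohol with little water favours π-closure over direct bromohydrin formation, and the product has no olefin left to over-brominate; closest known reaction types are Lewis-base-catalysed enantioselective bromonium polyene cyclization with this N-bromo reagent, N-bromoimide polyene cyclizations in fluorinated alcohols, and cinchona-alkaloid-catalysed halohydroxylation with water as nucleophile.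

**Compound list**
1 | (2E,6E,10E)-3,7,11,15-tetramethylhexadeca-2,6,10,14-tetraen-1-ol (all-trans-geranylgeraniol) | CC(C)=CCC/C(C)=C/CC/C(C)=C/CC/C(C)=C/CO | starting material
2 | [(2S,3S)-3-methyl-3-[(3E,7E)-4,8,12-trimethyltrideca-3,7,11-trien-1-yl]oxiran-2-yl]methanol | CC(C)=CCC/C(C)=C/CC/C(C)=C/CC[C@]1(C)O[C@H]1CO | intermediate
3 | (2S,5E,9E)-6,10,14-trimethyl-2-[(2R)-oxiran-2-yl]pentadeca-5,9,13-trien-2-ol (Payne epoxide, not isolated) | CC(C)=CCC/C(C)=C/CC/C(C)=C/CC[C@](C)(O)[C@H]1CO1 | intermediate
4 | (2R,3S,6E,10E)-3,7,11,15-tetramethylhexadeca-6,10,14-triene-1,2,3-triol | CC(C)=CCC/C(C)=C/CC/C(C)=C/CC[C@](C)(O)[C@H](O)CO | intermediate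
5 | (2R,3S,6E,10E)-2,3-dihydroxy-3,7,11,15-tetramethylhexadeca-6,10,14-trien-1-yl methanesulfonate (not isolated) | CC(C)=CCC/C(C)=C/CC/C(C)=C/CC[C@](C)(O)[C@H](O)COS(C)(=O)=O | intermediate
6 | (2S,3S,6E,10E)-1-chloro-3,7,11,15-tetramethylhexadeca-6,10,14-triene-2,3-diol | CC(C)=CCC/C(C)=C/CC/C(C)=C/CC[C@](C)(O)[C@H](O)CCl | intermediate
7 | (1S)-1-[(2S,5R,6S)-5-bromo-6-[(3E)-4,8-dimethylnona-3,7-dien-1-yl]-2,6-dimethyloxan-2-yl]-2-chloroethan-1-ol (not isolated) | CC(C)=CCC/C(C)=C/CC[C@]1(C)O[C@](C)([C@H](O)CCl)CC[C@H]1Br | intermediate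
8 | (1S)-1-[(2S,5R,6S)-5-bromo-6-{2-[(1R,2R,5R)-5-bromo-2-hydroxy-2,6,6-trimethylcyclohexyl]ethyl}-2,6-dimethyloxan-2-yl]-2-chloroethan-1-ol | CC1(C)[C@H](Br)CC[C@@](C)(O)[C@@H]1CC[C@]1(C)O[C@](C)([C@H](O)CCl)CC[C@H]1Br | target

**Totals**
Total step count: 4. Longest linear sequence: 4 steps (1 → 2 → 4 → 6 → 8).

**Steps most likely to fail, with fallbacks**

Step 4 is the weakest point. Water may open the terminal bromonium directly, the C11 cation may lose a proton instead of taking water, and the cinchona catalyst may not control the C14 face. The fallback sets out from 6 and separates ring closure from hydration. The two closures are run under anhydrous Lewis-base catalysis: 3,3'-bis(2,4,6-triisopropylphenyl)-1,1'-binaphthyl-2,2'-diyl N-(trifluoromethylsulfonyl)thiophosphoramide (10 mol%, enantiomer giving the 6R,14R products), 1,3-dibromo-5,5-dimethylhydantoin, toluene/CH2Cl2, −78 °C. Under these conditions the C11 cation ends by proton loss, giving the exocyclic C11-methylidene dibromide F1 together with the endocyclic C11=C12 alkene F2. Both are then hydrated at C11 by Mukaiyama hydration (Co(acac)2, PhSiH3, O2, THF; then Na2S2O3). They pass through the same tertiary C11 radical, which takes O2 from the equatorial side opposite the syn-axial C15 methyl, and the sequence comes back to the route at 8.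

Step 2 may stall or give triol contaminated by direct C2 opening in the hot aqueous base. The fallback sets out from 1 and avoids the Payne rearrangement. Epoxidation with D-(−)-diethyl tartrate (otherwise as in step 1) gives (2R,3R)-2,3-epoxygeranylgeraniol F3. Appel chlorination (PPh3, CCl4, NaHCO3, reflux) converts it into the (2S,3R)-1-chloro-2,3-epoxide F4. Dilute HClO4 in THF/H2O at 0 °C then opens the epoxide with water at the tertiary C3 with inversion while the C2–O bond is kept. This gives the same chlorodiol and comes back to the route at 6, bypassing 4.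

Step 3 may give bis-sulfonylation or poor mass balance on the triol. The fallback sets out from 4 and moves the chlorination to the end. Triol 4 is taken through the double bromocyclization under the step 4 conditions to the dibromo triol F5, in which the C3 oxygen is tied up in ring B. Its primary OH is then converted with MsCl/collidine into the primary mesylate F6 and displaced with LiCl in DMF, coming back to the route at 8.

**Further compounds**
F1 | step 4 | (1S)-1-[(2S,5R,6S)-5-bromo-6-{2-[(1S,3R)-3-bromo-2,2-dimethyl-6-methylidenecyclohexyl]ethyl}-2,6-dimethyloxan-2-yl]-2-chloroethan-1-ol | CC1(C)[C@H](Br)CCC(=C)[C@@H]1CC[C@]1(C)O[C@](C)([C@H](O)CCl)CC[C@H]1Br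
F2 | step 4 | (1S)-1-[(2S,5R,6S)-5-bromo-6-{2-[(1S,5R)-5-bromo-2,6,6-trimethylcyclohex-2-en-1-yl]ethyl}-2,6-dimethyloxan-2-yl]-2-chloroethan-1-ol | CC1(C)[C@H](Br)CC=C(C)[C@@H]1CC[C@]1(C)O[C@](C)([C@H](O)CCl)CC[C@H]1Br
F3 | step 2 | [(2R,3R)-3-methyl-3-[(3E,7E)-4,8,12-trimethyltrideca-3,7,11-trien-1-yl]oxiran-2-yl]methanol | CC(C)=CCC/C(C)=C/CC/C(C)=C/CC[C@@]1(C)O[C@@H]1CO
F4 | step 2 | (2S,3R)-2-(chloromethyl)-3-methyl-3-[(3E,7E)-4,8,12-trimethyltrideca-3,7,11-trien-1-yl]oxirane | CC(C)=CCC/C(C)=C/CC/C(C)=C/CC[C@@]1(C)O[C@@H]1CCl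
F5 | step 3 | (1R)-1-[(2S,5R,6S)-5-bromo-6-{2-[(1R,2R,5R)-5-bromo-2-hydroxy-2,6,6-trimethylcyclohexyl]ethyl}-2,6-dimethyloxan-2-yl]ethane-1,2-diol | CC1(C)[C@H](Br)CC[C@@](C)(O)[C@@H]1CC[C@]1(C)O[C@](C)([C@H](O)CO)CC[C@H]1Br
F6 | step 3 | (2R)-2-[(2S,5R,6S)-5-bromo-6-{2-[(1R,2R,5R)-5-bromo-2-hydroxy-2,6,6-trimethylcyclohexyl]ethyl}-2,6-dimethyloxan-2-yl]-2-hydroxyethyl methanesulfonate | CC1(C)[C@H](Br)CC[C@@](C)(O)[C@@H]1CC[C@]1(C)O[C@](C)([C@H](O)COS(C)(=O)=O)CC[C@H]1Br
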